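**Retrosynthetic overview**

1. Labels used throughout: ring A = C1 (CH bearing the ester oxygen), C2 (CH2), C3 and C4 (ring-fusion CH), C5=C6 (C6 carries the vinylic methyl); ring B = C3, C4, C7 (CMe2), C8, C9, C10, C11 (C(CH3)OH). In these labels the target is 1R,3R,4S,11S: H3 and H4 cis, C1–O on the face of H3/H4, C11–OH trans to H3.
2. Feature the plan rests on: the fifteen carbons of rings A and B with their four methyls are an unrearranged head-to-tail farnesyl chain, C4–C5=C6(Me)–C1–C2–C3=C11(Me)–C10–C9–C8=C7(Me)2. Only C4–C7 and C3–C4 stitch it together, and the C11 hydroxyl sits on the carbon where the cyclisation cation ends.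
3. Disconnections: the ester C(=O)–O bond at C1 (Steglich, silyl-protected isovanillic acid 9); C1–O (allylic hydroxylation of alcohol 5 from the convex face); C4–C7, C3–C4 and C11–O together (terpene-cyclase bicyclisation of farnesyl diphosphate 3 with water capture).
4. Ring order: the eleven-membered ring forms first (C4–C7), then the transannular C3–C4 bond divides it into rings A and B within the same enzymatic step. C3, C4 and C11 come from the cyclase, C1 from substrate-controlled selenium delivery.

Key step: step 3

Assumption: the tertiary allylic diphosphate through which the cyclase turns the 2E alkene of 3 into the cis C5=C6 alkene of ring A is drawn as (3R)-nerolidyl diphosphate; its handedness is fixed by the evolved fold, and the 3S form would serve the same mechanism.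

**Step 1**
Reactants: 1 (2E,6E)-farnesol
Product: 2 (2E,6E)-farnesyl chloride
Conditions: NCS, Me2S, CH2Cl2, −40 to 0 °C
Reagents that add atoms: N-chlorosuccinimide, O=C1CCC(=O)N1Cl
Why: Corey–Kim chlorination; the alkoxysulfonium salt of the primary allylic alcohol should be displaced by chloride at carbon without allylic transposition or loss of alkene geometry.

**Step 2**
Reactants: 2 (2E,6E)-farnesyl chloride
Product: 3 (2E,6E)-farnesyl diphosphate (handled as the trisammonium salt)
Conditions: (n-Bu4N)3HP2O7, MeCN, rt; then NH4+-form cation-exchange resin, aq NH4HCO3/i-PrOH; cellulose chromatography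
Reagents that add atoms: tris(tetrabutylammonium) hydrogen diphosphate, CCCC[N+](CCCC)(CCCC)CCCC.CCCC[N+](CCCC)(CCCC)CCCC.CCCC[N+](CCCC)(CCCC)CCCC.OP(=O)([O-])OP(=O)([O-])[O-]
Why: SN2 displacement of a primary allylic chloride by the diphosphate anion in a dipolar aprotic solvent, the standard synthesis of allylic diphosphates; both alkene geometries are retained.

**Step 3**
Reactants: 3 (2E,6E)-farnesyl diphosphate
Product: 5 (3R,4S,11S)-himachal-5-en-11-ol, via (3R)-nerolidyl diphosphate 4 (not isolated)
Conditions: evolved class 1 sesquiterpene synthase (himachalene-synthase scaffold, water-capture variant), MgCl2, HEPES buffer pH 7.5, glycerol, 30 °C, pentane overlay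
Reagents that add atoms: water, O
Why: Proposed new method: no cyclase is known that delivers this alcohol preparatively, but the cascade is that of the himachalene synthases up to the last cation: Mg2+-assisted ionisation of 3, return of diphosphate to the tertiary carbon C6 (4) and rotation give the cisoid allyl cation, C7 of the distal alkene adds to C4 (eleven-membered ring, cation at C8), a 1,3-hydride shift from C4 to C8 regenerates an allyl cation over C4–C5–C6 with the cis C5=C6 geometry that ring A needs, C3 of the central alkene adds to C4, and the tertiary C11 cation is taken by an active-site water instead of losing a proton. The closest known reaction types are the class 1 sesquiterpene synthases that form α-, β- and γ-himachalene by the same 1,11-closure, hydride shift and 1,6-closure, and the hydroxylating synthases of this class that end by water capture of a tertiary cation. The first closure is an 11-endo macrocyclisation (C7 and C8 both inside the ring); the second is transannular, 6-exo with respect to the C3=C11 alkene for ring A and, through the same C3–C4 bond, 7-endo for ring B. C3 and C4 are set together in that bond formation by the conformation in which the pocket holds the macrocycle (H3 and H4 on one side, cis fusion; absolute sense from the chain helicity). C11 is set by where the water sits: the target needs OH trans to H3, which means water adds to the cation face syn to the new C3–C4 bond, whereas the usual anti addition across the E C3=C11 alkene would give the C11 epimer, so the screen must select this face as well as hydration over deprotonation. The substrate secures the regiochemistry, since its head-to-tail methyl pattern makes C11 the tertiary cation terminus and places the methyls on C6, C7 (two) and C11 without rearrangement, while enantio- and diastereocontrol are asked of the evolved active site.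

**Step 4**
Reactants: 5 (3R,4S,11S)-himachal-5-en-11-ol
Product: 6 (1R,3R,4S,11S)-himachal-5-ene-1,11-diol
Conditions: SeO2 (0.3 equiv), t-BuOOH (2 equiv), CH2Cl2, 0 °C to rt
Reagents that add atoms: selenium dioxide (oxygen carrier), O=[Se]=O; tert-butyl hydroperoxide (terminal oxidant), CC(C)(C)OO
Why: Riley-type allylic hydroxylation in which the ene reaction puts selenium on C5 and removes hydrogen from the ring CH2 at C1 (allylic to the more substituted alkene carbon, ring CH2 preferred over CH3) and the [2,3]-sigmatropic shift then carries oxygen to C1 on the same face; selenium should approach the convex face of the cis-fused bicycle (the face of H3 and H4, away from ring B and the C7 methyls), which gives the 1R alcohol.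

**Step 5**
Reactants: 7 isovanillic acid
Product: 9 3-(tert-butyldimethylsilyloxy)-4-methoxybenzoic acid, via bis-silylated isovanillic acid 8 (not isolated)
Conditions: TBSCl (2.3 equiv), imidazole, DMF, rt; then AcOH/THF/H2O, rt
Reagents that add atoms: tert-butyldimethylsilyl chloride, CC(C)(C)[Si](C)(C)Cl
Why: silylation of both the phenol and the carboxyl group followed by selective hydrolysis of the far more labile silyl ester, which should leave the aryl silyl ether intact.

**Step 6**
Reactants: 6 (1R,3R,4S,11S)-himachal-5-ene-1,11-diol; 9 3-(tert-butyldimethylsilyloxy)-4-methoxybenzoic acid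
Product: 10 (1R,3R,4S,11S)-11-hydroxyhimachal-5-en-1-yl 3-(tert-butyldimethylsilyloxy)-4-methoxybenzoate
Conditions: DCC, DMAP, CH2Cl2, 0 °C to rt
Reagents that add atoms: none
Why: Steglich esterification; the acylpyridinium should acylate the secondary allylic C1–OH with retention (the C1–O bond of 6 is not broken), while the tertiary C11–OH is too hindered to react.

**Step 7**
Reactants: 10 (1R,3R,4S,11S)-11-hydroxyhimachal-5-en-1-yl 3-(tert-butyldimethylsilyloxy)-4-methoxybenzoate
Product: 11 (1R,3R,4S,11S)-11-hydroxyhimachal-5-en-1-yl 3-hydroxy-4-methoxybenzoate
Conditions: TBAF, AcOH, THF, 0 °C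
Reagents that add atoms: none
Why: fluoride-mediated desilylation of the aryl silyl ether, buffered with acetic acid so that the liberated phenoxide does not attack the benzoate; no stereocentre is touched.

**Compound list**

1 | (2E,6E)-farnesol | CC(C)=CCC/C(C)=C/CC/C(C)=C/CO | starting material
2 | (2E,6E)-farnesyl chloride | CC(C)=CCC/C(C)=C/CC/C(C)=C/CCl | intermediate
3 | (2E,6E)-farnesyl diphosphate (handled as the trisammonium salt, drawn as the free acid) | CC(C)=CCC/C(C)=C/CC/C(C)=C/COP(=O)(O)OP(=O)(O)O | intermediate
4 | (3R,6E)-nerolidyl diphosphate, enzyme-bound (nerolidyl numbering) | C=C[C@](C)(OP(=O)(O)OP(=O)(O)O)CC/C=C(\C)CCC=C(C)C | intermediate (not isolated)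
5 | (3R,4S,11S)-himachal-5-en-11-ol in the labels of the overview (2-himachalen-7-ol skeleton in himachalane numbering; cis-fused, C11–OH trans to H3) | C1C[C@@H]2[C@H](C=C1C)C(C)(C)CCC[C@]2(C)O | intermediate
6 | (1R,3R,4S,11S)-himachal-5-ene-1,11-diol (C1–OH cis to H3 and H4) | O[C@@H]1C[C@@H]2[C@H](C=C1C)C(C)(C)CCC[C@]2(C)O | intermediate
7 | isovanillic acid (3-hydroxy-4-methoxybenzoic acid) | COc1ccc(C(=O)O)cc1O | starting material
8 | tert-butyldimethylsilyl 3-(tert-butyldimethylsilyloxy)-4-methoxybenzoate | COc1ccc(C(=O)O[Si](C)(C)C(C)(C)C)cc1O[Si](C)(C)C(C)(C)C | intermediate (not isolated)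
9 | 3-(tert-butyldimethylsilyloxy)-4-methoxybenzoic acid | COc1ccc(C(=O)O)cc1O[Si](C)(C)C(C)(C)C | intermediate
10 | (1R,3R,4S,11S)-11-hydroxyhimachal-5-en-1-yl 3-(tert-butyldimethylsilyloxy)-4-methoxybenzoate | COc1ccc(C(=O)O[C@@H]2C[C@@H]3[C@H](C=C2C)C(C)(C)CCC[C@]3(C)O)cc1O[Si](C)(C)C(C)(C)C | intermediate
11 | (1R,3R,4S,11S)-11-hydroxyhimachal-5-en-1-yl 3-hydroxy-4-methoxybenzoate (CNP0210711.3) | COc1ccc(C(=O)O[C@@H]2C[C@@H]3[C@H](C=C2C)C(C)(C)CCC[C@]3(C)O)cc1O | target

Total step count: 7. Longest linear sequence: 6 steps (steps 1, 2, 3, 4, 6, 7).

**Steps most likely to fail**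

Step 3 (key step, proposed new method). What may go wrong: the evolved cyclases may keep deprotonating the C11 cation instead of hydrating it, may deliver water only to the anti face (wrong configuration at C11), or may fold the chain into the mirror-image ring fusion. Fallback with known chemistry, setting out from 3: a characterised himachalene synthase of the matching enantiomeric series, used without any engineering of the quench, should convert 3 into (3R,4S)-α-himachalene F1, which carries an exocyclic methylene at C11. Mukaiyama hydration of F1 (Co(acac)2, PhSiH3, O2, i-PrOH, rt) should hydrate the more accessible 1,1-disubstituted alkene in Markovnikov fashion and leave the trisubstituted C5=C6 alkene alone, to give the tertiary alcohol 5 together with its C11 epimer (3R,4S,11R)-himachal-5-en-11-ol F2. The two are separated by chromatography, and the route is rejoined at 5.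

Step 4. What may go wrong: ene attack at the vinylic methyl instead of the C1 methylene, over-oxidation to the enone, or oxygen delivery to the concave face. Fallback setting out from 5: the only allylic methylene is oxidised to the enone (3R,4S,11S)-11-hydroxyhimachal-5-en-1-one F3 (CrO3·3,5-dimethylpyrazole, CH2Cl2, −20 °C). Luche reduction (NaBH4, CeCl3·7H2O, MeOH, −78 °C) should deliver hydride from the open convex face and give (1S,3R,4S,11S)-himachal-5-ene-1,11-diol F4. Mitsunobu esterification of F4 with acid 9 (PPh3, DIAD, THF, 0 °C) inverts C1 and rejoins the route at 10; any 6 formed in the reduction is carried through step 6 as planned.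

Step 2. What may go wrong: loss of the allylic diphosphate by hydrolysis or elimination during displacement, ion exchange and chromatography. Fallback setting out from 1: one-pot phosphorylation of the alcohol oxygen with trichloroacetonitrile and bis(triethylammonium) hydrogen phosphate in MeCN (activation of phosphate instead of the carbon electrophile) gives (2E,6E)-farnesyl monophosphate F5 and, by further phosphorylation in the same pot, the diphosphate. Chromatography on silica (i-PrOH/conc. aq NH3/H2O) separates the diphosphate, and the route is rejoined at 3.

**Further compounds**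

F1 | step 3 | (3R,4S)-α-himachalene (himachala-5,11(exocyclic)-diene in the labels of the overview) | C1C[C@@H]2[C@H](C=C1C)C(C)(C)CCCC2=C
F2 | step 3 | (3R,4S,11R)-himachal-5-en-11-ol (C11 epimer of 5) | C1C[C@@H]2[C@H](C=C1C)C(C)(C)CCC[C@@]2(C)O
F3 | step 4 | (3R,4S,11S)-11-hydroxyhimachal-5-en-1-one | O=C1C[C@@H]2[C@H](C=C1C)C(C)(C)CCC[C@]2(C)O
F4 | step 4 | (1S,3R,4S,11S)-himachal-5-ene-1,11-diol (C1 epimer of 6) | O[C@H]1C[C@@H]2[C@H](C=C1C)C(C)(C)CCC[C@]2(C)O
F5 | step 2 | (2E,6E)-farnesyl monophosphate | CC(C)=CCC/C(C)=C/CC/C(C)=C/COP(=O)(O)O
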